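Each turn of the chain took one starting material and one partner and gave one target, while each turn of self-condensation took two starting material and gave no target. Starting material therefore had two main sinks, and I left this note for the bench on how they shared it.

| setting | spring | midnight | autumn | winter |
|---|---|---|---|---|
| starting material | 0.050 M | 0.050 M (fed, over 1.00 d) | 0.050 M | 0.050 M |
| partner | 0.0525 M | 0.0525 M | 0.0525 M | 0.0525 M (fed, over 1.00 d) |
| initiator | 0.90 mM | 0.90 mM | 0.90 mM | 0.90 mM |
| remark | one stirred flow tank at steady state, fed with the mixture as stated, mean residence time 2.0 d | all but starting material at the start; starting material goes in evenly over 1.00 d, the run ends at 2.0 d | everything together in a closed stirred flask, run for 2.0 d | all but partner at the start; partner goes in evenly over 1.00 d, the run ends at 2.0 d |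
| time |  | 2.0 d | 2.0 d | 2.0 d |

1. order of the set-ups by the amount of target at the outlet or at the end, in percent of the starting material put in, highest first (spring / midnight / autumn / winter)
2. amount of target at the outlet or at the end, in percent of the starting material put in, spring
3. amount of target at the outlet or at the end, in percent of the starting material put in, midnight
4. amount of target at the outlet or at the end, in percent of the starting material put in, autumn
5. amount of target at the outlet or at the end, in percent of the starting material put in, winter

- in percentages every species weighs as the starting material in it: one ended chains A or self-condensation product counts as two
- a doubled species enters its step squared and goes two at a time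
- the stated concentrations are those of everything mixed, before any reaction; amounts are the same in each set-up
- the feed brings no volume worth counting
- run time (midnight): 2.0 d

    initiator → 2 initiating radical (k1 = 1.5 × 10⁻⁴ min⁻¹)
    starting material + initiating radical → capped initiator + first chain carrier (k2 = 88000 M⁻¹ s⁻¹)
    partner + first chain carrier → target + second chain carrier (k3 = 13000 M⁻¹ s⁻¹)
    starting material + second chain carrier → by-product + first chain carrier (k4 = 2.9 × 10⁵ M⁻¹ min⁻¹)
    first chain carrier → ended carrier (k5 = 21 min⁻¹)
    2 first chain carrier → ended chains A (k6 = 2 × 10⁸ M⁻¹ s⁻¹)
    2 second chain carrier → ended chains B (k7 = 7.3 × 10⁷ M⁻¹ s⁻¹)
    2 starting material → self-condensation product (k8 = 0.067 M⁻¹ min⁻¹)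

I froze the second chain carrier, the resting state, where initiation balanced its own termination, at 5.55 × 10⁻⁹ M. The initiator's half-life of 3.2 d was longer than the 2.0 d run, and this level followed its square root, so I held the charge in the dosed and closed flasks. The chain was then pseudo-first-order in starting material, with constant 0.00161 min⁻¹.

I called 0.0120 M the break-even level: the concentration of starting material at which the chain and self-condensation consume it equally fast. At any moment, target's share of the starting material consumed was one over one plus the ratio of its level to break-even. With partner at its full charge and starting material at break-even, first chain carrier stood at 0.0851 of the second, less than the second, so I kept the freeze.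

By my reckoning the midnight dose held starting material near 0.0112 M, about break-even, so I told my successor not to hurry that dose. Adding the tail after dosing gave 56.0 %.

In spring the tank's initiator was lower, which gave constant 0.00135 min⁻¹, level 0.00670 M and 51.9 %.

In autumn, summing the shares as starting material fell gave 39.4 %.

In winter, the first half-life of starting material by self-condensation alone was about 149 min, and by then 10.4 % of the partner had arrived. Starting the autumn sum from half the charge gave a crude 27.0 %.

My order was midnight > spring > autumn > winter.

The forecast gave midnight > spring > autumn > winter, with 51 % for spring, 53 % for midnight, 37 % for autumn and 22.5 % for winter, where starting material “self-condenses while partner is scarce”.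

The flasks gave midnight > spring > autumn > winter: spring 51.4 %, midnight 54.1 %, autumn 37.5 %, winter 23.5 %.

In midnight, starting material peaked at a reading of 0.0116 M, which against break-even reckoned to a target share of 50.8 % at that peak. The neighbouring midnight flask held 0.20 M of starting material. Break-even put its dose level at 0.0267 M and asked for 0.0678 M of target, more than its 0.0525 M of partner. That flask ended with 25.5 % of its charge as target and 2.83 % of its partner left.

The constants were set for the occasion.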